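**Conventions.** Prenyl = 3-methylbut-2-en-1-yl; Boc = tert-butoxycarbonyl; allyl = prop-2-en-1-yl. Ring atoms of the pyrazinone are numbered N1 (bearing O), C2 (carbonyl), C3 (methyl), N4, C5 (methoxy), C6 (indolylmethyl).

## The problem

Astepyrazinoxide 23 joins a 7-prenylindole to a fully substituted pyrazin-2(1H)-one through one methylene group. The rings are not fused, so the work lies in building the chain at indole C3 and the six-membered heteroaromatic ring. The pyrazinone carries a different substituent on every atom, and its two oxygen functions must be told apart: the one on N1 ends free, the one on C5 ends as a methyl ether. The target has no stereocentre and no configured double bond. The only sp3 centre that arises in the ring, C6, becomes sp2 on aromatization, so nothing needs to be controlled.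

The fragile groups set the limits:
- The prenyl olefin adds acid, or closes onto the indole nitrogen to a six-membered ring. It is also hydrogenated, and it reacts with electrophilic oxidants and nitroso compounds.
- The N–O bond is cleaved by reduction.
- The free N-hydroxypyrazinone is acidic and binds metals.
- An indol-3-ylacetaldehyde condenses with itself.

The feature that opens the molecule is the sequence O–N1–C6–C5(=O)–N4, with N1 acylated by the C2(=O)–C3(=O)–CH3 unit. Atom for atom this is the adduct of an O-substituted aldoxime (C6=N1–O), an isocyanide (C5, N4) and pyruvic acid (C2, C3, methyl). Because C2 and C3 arrive as a 1,2-dicarbonyl, condensation alone gives the aromatic ring.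

## Retrosynthesis

**23 to 21.** The O–allyl bond on N1 and the N–Boc bond of the indole are cut last, through 22. A benzyl ether is set aside because hydrogenolysis would reduce the prenyl group and endanger the N–O bond, and boron halides would attack the prenylindole. An allyl ether leaves with Pd(PPh3)4 (zerovalent palladium) and an amine at room temperature. The Boc group stays on during deallylation so that the indole cannot capture the allyl fragment. It is then removed by K2CO3 in methanol, where methoxide exchange at C5 is degenerate. The forward step must leave the olefin, the N–O bond and the methyl ether alone.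

**21 to 20.** The O–CH3 bond at C5 is cut. Since N1–O is allylated from the start, the C5 hydroxyl of 20 is the only acidic site, so the two oxygens are differentiated by construction. Carrying the methoxy group earlier would mean a labile open-chain imidate. The forward step must methylate oxygen and not C6 or N4.

**20 to 17.** The ring is opened at C3=N4, which leads back through hydroxy lactam 19 to keto amide 18. Its primary amide nitrogen is masked in 17 as a 2-nitrobenzyl amide. Cutting N1–C6 instead would require an indolylpyruvic acid (see Alternative 3). Cutting N1–C2 alone would leave a hindered N-alkoxy amino amide to acylate with an activated keto acid. The chosen cut leaves an acyclic precursor whose ring closure is a 6-exo-trig condensation of an amide with a reactive methyl ketone. The forward step needs a neutral unmasking of N4, for which light is used.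

**17 to 11, 14 and 15.** This is the key disconnection: C5–C6 and N1–C2 are cut together, through imidate 16. Three fragments of low complexity result: oxime ether 11, isocyanide 14 and pyruvic acid 15. Stepwise neighbours (cyanide addition to 11, then acylation and hydration) form the same bonds in three operations and need an acid chloride of 15. The forward reaction must make the weakly electrophilic oxime ether react faster than the ketone of 15.

**14 to 13 to 12.** The isocyanide carbon is traced to a formyl group on the amine of 12. The two steps are formylation and dehydration.

**11 to 8 and 9, then 8 to 7, 6 and 4.** The C=N bond is cut to alkoxyamine salt 9 and aldehyde 10. Aldehyde 10 is not isolated but released from enol ether 8 in the same flask. Enol ether 8 comes from aldehyde 7 by a one-carbon Wittig homologation; the carbon added here becomes C6. Aldehyde 7 is the Boc derivative of 6, and 6 arises by C3 formylation of 4 through iminium salt 5. Direct C3 alkylation of 4 with a two-carbon aldehyde equivalent would be shorter but is poorly precedented. The formylation and Wittig sequence is standard on N-acylindoles.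

**4 to 1 and 2.** The C7–CH2 bond is cut to the C7 anion 3, derived from bromide 1, and prenyl bromide 2. The classical alternative is a four-step aza-Claisen sequence on the 2,3-dihydro heterocycle, which is longer. The forward step must alkylate carbon, not nitrogen, and without allylic transposition.

## Roads not taken

**Alternative 1:** The cut lies in the indole, at N1–C7a and N1–C2 (indole numbering). The forward key step is a Paal–Knorr condensation of the 1,4-keto aldehyde A1 with NH4OAc in acetic acid. It closes the pyrrole ring of the racemic tetrahydroindole A2, whose carbocycle is then dehydrogenated to 4.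
- Merits: only enolate alkylations and a condensation are needed, no organolithium reagent is used, and the prenyl position is fixed as a ketone α-substituent.
- Weak points: the late aromatization must remove four hydrogens next to a prenyl group. DDQ or hot Pd/C would attack or isomerize that olefin and the electron-rich pyrrole. A1 needs two regiocontrolled alkylations and an aldehyde unmasking. The stereocentre of A2 is made only to be destroyed.
- Comparison: the road needs at least five steps to reach 4, which step 1 reaches in one, and it contributes nothing to the pyrazinone. It does avoid cryogenic tert-butyllithium and the N- versus C-alkylation question. The chosen plan sets against this its brevity and the absence of any dehydrogenation beside the prenyl group.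

**Alternative 2:** Three bonds of the benzene ring are cut: C3a–C7a, C4–C5 and C6–C7 (indole numbering). The forward key step is a RhCl(PPh3)3-catalysed cyclotrimerization of the N-tosyl ynamide diyne A3 with acetylene A4. It forms the benzene ring and the five-membered nitrogen ring together and gives the N-tosylindoline A5.
- Merits: two rings form in one operation, and the tether fixes the position of the prenyl group without ambiguity.
- Weak points: A3 requires N-alkynylation of a sulfonamide with a bromoalkyne that holds a skipped enyne, whose doubly activated CH2 isomerizes easily. Gaseous A4 must outcompete self-trimerization of A3. A5 still needs desulfonylation and dehydrogenation to reach 4.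
- Comparison: about six steps replace one. This road would be the better choice if further substituents were wanted on the benzene ring, and its key step builds rings where the Ugi coupling builds none. For this target, the indole nucleus can be bought with a handle at C7, so building it is wasted effort.

**Alternative 3:** The pyrazinone is cut at N1–C6. In the forward key step, TsOH in toluene makes the hydroxamate N–H of the keto amide A6 add to its ketone and lose water, closing the ring to the alkylidene piperazinedione A7. A double tautomerization (C3–H to the exocyclic carbon, N4–H to O5) would then give the aromatic tautomer of A7, followed by O-methylation and debenzylation.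
- Merits: the key step closes the ring. No isocyanide and no light source are needed. C3, its methyl group and N4 are bought as an amino acid, and the end game converges on the chosen one.
- Weak points: A6 requires the indolylpyruvic acid A8, which is enolized, air-sensitive and awkward to activate for amide coupling. The closure asks a hindered, weakly nucleophilic N-alkoxy amide nitrogen to add to a ketone that is largely enolized into conjugation with the indole. It runs under hot sulfonic acid with a free indole N–H and a prenyl group, the conditions under which the prenyl group closes onto the indole nitrogen. The stereocentre of A6 is sacrificed.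
- Comparison: this road is of similar length and simpler in equipment, and in those respects it is as good or better. The chosen plan sets against it three things. All bond formation around C6 runs under near-neutral Lewis acid conditions on N-Boc intermediates. The ring closes by attack of a primary amide on a reactive methyl ketone in warm acetic acid. No arylpyruvic acid is handled.

Key step: step 8

Remark: 23 has no stereocentre. Compounds 16 to 19 are racemic (19 as a diastereomer mixture) and 8 and 11 are E/Z mixtures; none of this reaches the target. Compounds 1, 2, 9, 12 and 15 are taken as purchasable.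

## Route

Step 1
Reactants: 1 7-bromo-1H-indole; 2 1-bromo-3-methylbut-2-ene (prenyl bromide)
Product: 4 7-prenyl-1H-indole, via 7-lithioindol-1-yl potassium 3 (not isolated)
Conditions: KH, THF, 0 °C; t-BuLi (2 equiv), −78 °C; then 2, −78 °C to rt; H2O
Reagents that add atoms: none
Why: KH removes the N–H and bromine–lithium exchange with two equivalents of tert-butyllithium then gives 3 (halogen–metal exchange on an unprotected bromoindole). At −78 °C the aryllithium is far more nucleophilic than the potassium amide and displaces bromide from the primary allylic carbon of 2 (SN2), placing the unrearranged prenyl group on C7.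

Step 2
Reactants: 4 7-prenyl-1H-indole
Product: 6 7-prenyl-1H-indole-3-carbaldehyde, via iminium chloride 5 (not isolated)
Conditions: POCl3, DMF, 0 °C to rt; then aq NaOH, 0 °C to rt
Reagents that add atoms: N,N-dimethylformamide, CN(C)C=O; water, O
Why: Vilsmeier–Haack formylation: the chloroiminium ion attacks indole C3, the most nucleophilic site, far faster than the trisubstituted olefin. Cold aqueous base hydrolyses iminium salt 5 to the aldehyde.

Step 3
Reactants: 6 7-prenyl-1H-indole-3-carbaldehyde
Product: 7 tert-butyl 3-formyl-7-prenylindole-1-carboxylate
Conditions: Boc2O, DMAP (cat.), MeCN, rt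
Reagents that add atoms: di-tert-butyl dicarbonate, CC(C)(C)OC(=O)OC(=O)OC(C)(C)C
Why: DMAP-catalysed acylation of the indole nitrogen, made more acidic by the 3-formyl group. The carbamate turns the vinylogous formamide into a normal aryl aldehyde for the Wittig reaction and lowers indole nucleophilicity for the later steps.

Step 4
Reactants: 7 tert-butyl 3-formyl-7-prenylindole-1-carboxylate
Product: 8 tert-butyl 3-(2-methoxyethenyl)-7-prenylindole-1-carboxylate (E/Z mixture)
Conditions: Ph3P(CH2OMe)Cl, KN(SiMe3)2, THF, 0 °C; then 7, 0 °C to rt
Reagents that add atoms: (methoxymethyl)triphenylphosphonium chloride, COC[P+](c1ccccc1)(c1ccccc1)c1ccccc1.[Cl-]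
Why: Wittig methoxymethylenation with a non-stabilised ylide, which does not attack the carbamate. The olefin geometry is irrelevant because both isomers give the same aldehyde in step 5.

Step 5
Reactants: 8 tert-butyl 3-(2-methoxyethenyl)-7-prenylindole-1-carboxylate; 9 O-allylhydroxylamine hydrochloride
Product: 11 tert-butyl 3-[2-(allyloxyimino)ethyl]-7-prenylindole-1-carboxylate (E/Z mixture at C=N), via aldehyde 10 (not isolated)
Conditions: 9 (1.5 equiv), THF–H2O (4:1), 45 °C; aq NaHCO3 work-up
Reagents that add atoms: none
Why: The alkoxyammonium salt is acidic enough to protonate the enol ether, and water releases aldehyde 10. The α-effect nitrogen of 9 traps it at once as the oxime ether (enol ether hydrolysis and oximation in one pot), so the self-condensing aldehyde never accumulates. The indole carbamate tolerates this mild aqueous acid.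

Step 6
Reactants: 12 2-nitrobenzylamine hydrochloride
Product: 13 N-(2-nitrobenzyl)formamide
Conditions: HCO2Et, Et3N, reflux
Reagents that add atoms: ethyl formate, CCOC=O
Why: N-Formylation of a primary amine by aminolysis of ethyl formate, after the amine is freed from its salt with Et3N.

Step 7
Reactants: 13 N-(2-nitrobenzyl)formamide
Product: 14 2-nitrobenzyl isocyanide
Conditions: POCl3, Et3N, CH2Cl2, −20 to 0 °C
Reagents that add atoms: none
Why: Dehydration of an N-monosubstituted formamide with POCl3 and Et3N is the standard isocyanide synthesis. The low temperature protects the acidic benzylic position.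

Step 8
Reactants: 11 tert-butyl 3-[2-(allyloxyimino)ethyl]-7-prenylindole-1-carboxylate; 14 2-nitrobenzyl isocyanide; 15 pyruvic acid
Product: 17 racemic tert-butyl 3-{2-[(allyloxy)(2-oxopropanoyl)amino]-3-[(2-nitrobenzyl)amino]-3-oxopropyl}-7-prenylindole-1-carboxylate (Ugi adduct), via imidate 16 (not isolated)
Conditions: ZnCl2 (1 equiv), THF, rt; 15 added slowly
Reagents that add atoms: none
Why: ZnCl2, helped by the proton of 15, coordinates the oxime nitrogen and makes the C=N carbon electrophilic enough for attack by the isocyanide carbon of 14, which forms C5–C6 and a nitrilium ion. Pyruvate adds to the nitrilium carbon to give imidate 16, and a 1,4 O-to-N acyl shift (Mumm rearrangement) through a five-membered transition state onto the alkoxyamine nitrogen forms N1–C2 irreversibly. The closest known reaction type is the ZnCl2-promoted Ugi-type three-component coupling of preformed O-alkyl aldoximes with carboxylic acids and isocyanides, which gives N-alkoxy α-acylamino amides. No ring is closed. The one new stereocentre, C6, forms without any controlling element, so 17 is racemic; this is accepted because C6 becomes sp2 in step 9. The selectivity needed is chemoselectivity: the isocyanide must add to the oxime carbon and not to the pyruvoyl ketone (Passerini pathway), which Lewis acid activation of the C=N bond in an aprotic solvent and slow addition of 15 should secure, and the alkoxyamine must not condense with that ketone, which its use as the preformed oxime ether secures. The Boc group keeps the indole from adding to the activated C=N bond, and both oxime isomers give the same adduct.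

Step 9
Reactants: 17 racemic Ugi adduct
Product: 20 1-allyloxy-5-hydroxy-3-methyl-6-[(1-Boc-7-prenylindol-3-yl)methyl]pyrazin-2(1H)-one, via primary amide 18 (not isolated), via hydroxy lactam 19 (not isolated)
Conditions: hν (365 nm), 2,3-dimethylbuta-1,3-diene (10 equiv), MeCN, argon, rt; then AcOH, 50 °C
Reagents that add atoms: none
Why: Photolysis of an N-(2-nitrobenzyl) amide: the excited nitro group abstracts a benzylic hydrogen and the aci-nitro form collapses to primary amide 18 and 2-nitrosobenzaldehyde, which the diene removes by hetero-Diels–Alder reaction before it can undergo an ene reaction with the prenyl group. N4 then adds 6-exo-trig to the C3 ketone to give hydroxy lactam 19; any ring-closed tautomer of 17 converges on the same intermediate. Acid-catalysed loss of water and enolisation of C6–H toward O5 give the aromatic 5-hydroxypyrazinone (amide–ketone cyclocondensation), erasing the C6 stereocentre.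

Step 10
Reactants: 20 1-allyloxy-5-hydroxy-3-methyl-6-[(1-Boc-7-prenylindol-3-yl)methyl]pyrazin-2(1H)-one
Product: 21 1-allyloxy-5-methoxy-3-methyl-6-[(1-Boc-7-prenylindol-3-yl)methyl]pyrazin-2(1H)-one
Conditions: MeI, Ag2CO3, toluene, rt to 40 °C, dark, argon
Reagents that add atoms: iodomethane, CI
Why: Silver-assisted O-alkylation of a hydroxyazine (lactim ether formation). The C5 hydroxyl holds the only acidic proton, N1 is blocked by the allyloxy group, methylation at N4 or C6 would break the aromatic ring, and the halophilic silver ion favours reaction at oxygen.

Step 11
Reactants: 21 1-allyloxy-5-methoxy-3-methyl-6-[(1-Boc-7-prenylindol-3-yl)methyl]pyrazin-2(1H)-one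
Product: 23 astepyrazinoxide (1-hydroxy-5-methoxy-3-methyl-6-[(7-prenyl-1H-indol-3-yl)methyl]pyrazin-2(1H)-one), via N-hydroxypyrazinone 22 (not isolated)
Conditions: Pd(PPh3)4 (5 mol %), morpholine, THF, rt; then K2CO3, MeOH, 40 °C; aq citric acid work-up
Reagents that add atoms: none
Why: Tsuji–Trost deallylation: Pd(PPh3)4 ionises the allyl–oxygen bond of the N-allyloxypyrazinone, a good leaving group, and morpholine captures the π-allyl complex, which the Boc-deactivated indole cannot do. K2CO3 in methanol then cleaves the crowded indole carbamate by methanolysis; under these conditions methoxide exchange at C5 is degenerate, and the prenyl olefin and N–O bond are untouched.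

## Compound list

1 | 7-bromo-1H-indole | Brc1cccc2cc[nH]c12 | starting material
2 | 1-bromo-3-methylbut-2-ene (prenyl bromide) | CC(C)=CCBr | starting material
3 | 7-lithioindol-1-yl potassium (not isolated) | [Li]c1cccc2cc[n-]c12.[K+] | intermediate
4 | 7-(3-methylbut-2-en-1-yl)-1H-indole (7-prenylindole) | CC(C)=CCc1cccc2cc[nH]c12 | intermediate
5 | N-[(7-prenyl-1H-indol-3-yl)methylidene]-N-methylmethanaminium chloride (not isolated) | C[N+](C)=Cc1c[nH]c2c(CC=C(C)C)cccc12.[Cl-] | intermediate
6 | 7-prenyl-1H-indole-3-carbaldehyde | O=Cc1c[nH]c2c(CC=C(C)C)cccc12 | intermediate
7 | tert-butyl 3-formyl-7-prenylindole-1-carboxylate | O=Cc1cn(C(=O)OC(C)(C)C)c2c(CC=C(C)C)cccc12 | intermediate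
8 | tert-butyl 3-(2-methoxyethenyl)-7-prenylindole-1-carboxylate (E/Z mixture) | COC=Cc1cn(C(=O)OC(C)(C)C)c2c(CC=C(C)C)cccc12 | intermediate
9 | O-allylhydroxylamine hydrochloride | C=CCON.Cl | starting material
10 | tert-butyl 3-(2-oxoethyl)-7-prenylindole-1-carboxylate (not isolated) | O=CCc1cn(C(=O)OC(C)(C)C)c2c(CC=C(C)C)cccc12 | intermediate
11 | tert-butyl 3-[2-(allyloxyimino)ethyl]-7-prenylindole-1-carboxylate (E/Z mixture at C=N) | C=CCON=CCc1cn(C(=O)OC(C)(C)C)c2c(CC=C(C)C)cccc12 | intermediate
12 | 2-nitrobenzylamine hydrochloride | NCc1ccccc1[N+](=O)[O-].Cl | starting material
13 | N-(2-nitrobenzyl)formamide | O=CNCc1ccccc1[N+](=O)[O-] | intermediate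
14 | 2-nitrobenzyl isocyanide | [C-]#[N+]Cc1ccccc1[N+](=O)[O-] | intermediate
15 | pyruvic acid (2-oxopropanoic acid) | CC(=O)C(=O)O | starting material
16 | racemic O-pyruvoyl imidate: mixed anhydride of pyruvic acid and 2-(allyloxyamino)-3-(1-Boc-7-prenylindol-3-yl)-N-(2-nitrobenzyl)propanimidic acid (not isolated) | CC(=O)C(=O)OC(=NCc1ccccc1[N+](=O)[O-])C(Cc1cn(C(=O)OC(C)(C)C)c2c(CC=C(C)C)cccc12)NOCC=C | intermediate
17 | racemic tert-butyl 3-{2-[(allyloxy)(2-oxopropanoyl)amino]-3-[(2-nitrobenzyl)amino]-3-oxopropyl}-7-prenylindole-1-carboxylate (Ugi adduct) | CC(=O)C(=O)N(OCC=C)C(Cc1cn(C(=O)OC(C)(C)C)c2c(CC=C(C)C)cccc12)C(=O)NCc1ccccc1[N+](=O)[O-] | intermediate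
18 | racemic tert-butyl 3-{2-[(allyloxy)(2-oxopropanoyl)amino]-3-amino-3-oxopropyl}-7-prenylindole-1-carboxylate (not isolated) | CC(=O)C(=O)N(OCC=C)C(Cc1cn(C(=O)OC(C)(C)C)c2c(CC=C(C)C)cccc12)C(N)=O | intermediate
19 | 1-allyloxy-3-hydroxy-3-methyl-6-[(1-Boc-7-prenylindol-3-yl)methyl]piperazine-2,5-dione, racemic diastereomer mixture (not isolated) | CC1(O)NC(=O)C(Cc2cn(C(=O)OC(C)(C)C)c3c(CC=C(C)C)cccc23)N(OCC=C)C1=O | intermediate
20 | 1-allyloxy-5-hydroxy-3-methyl-6-[(1-Boc-7-prenylindol-3-yl)methyl]pyrazin-2(1H)-one | Cc1nc(O)c(Cc2cn(C(=O)OC(C)(C)C)c3c(CC=C(C)C)cccc23)n(OCC=C)c1=O | intermediate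
21 | 1-allyloxy-5-methoxy-3-methyl-6-[(1-Boc-7-prenylindol-3-yl)methyl]pyrazin-2(1H)-one | COc1nc(C)c(=O)n(OCC=C)c1Cc1cn(C(=O)OC(C)(C)C)c2c(CC=C(C)C)cccc12 | intermediate
22 | 1-hydroxy-5-methoxy-3-methyl-6-[(1-Boc-7-prenylindol-3-yl)methyl]pyrazin-2(1H)-one (not isolated) | COc1nc(C)c(=O)n(O)c1Cc1cn(C(=O)OC(C)(C)C)c2c(CC=C(C)C)cccc12 | intermediate
23 | astepyrazinoxide, 1-hydroxy-5-methoxy-3-methyl-6-{[7-(3-methylbut-2-en-1-yl)-1H-indol-3-yl]methyl}pyrazin-2(1H)-one | COc1nc(C)c(=O)n(O)c1Cc1c[nH]c2c(CC=C(C)C)cccc12 | target

## Step count and risks

Total step count: 11. Longest linear sequence: 9 steps (steps 1 to 5 and 8 to 11, from 1 to 23). Steps 6 and 7 are a two-step branch to 14.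

**Step 8, the key step.** The oxime ether is a weak electrophile. The most likely failure is consumption of the isocyanide by Passerini-type addition to the ketone of pyruvic acid, or by ZnCl2-induced oligomerization, before it adds to the C=N bond. The fallback removes the competing electrophile from the acid component and adjusts the oxidation level afterwards. Setting out from 11 and 14, the coupling would be run under the same ZnCl2 conditions with (S)-lactic acid in place of 15. This gives the lactamide tert-butyl 3-{2-[(allyloxy)((2S)-2-hydroxypropanoyl)amino]-3-[(2-nitrobenzyl)amino]-3-oxopropyl}-7-prenylindole-1-carboxylate F1 as both C6 epimers. Dess–Martin oxidation of its secondary alcohol returns the route to 17.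

**Step 9.** The pyruvoyl amide absorbs weakly near 365 nm. Competing Norrish–Yang hydrogen abstraction from the O–CH2 or C6–H positions may consume material, as may an ene reaction of the nitroso by-product with the prenyl group or incomplete dehydration of 19. The fallback closes the ring before the photolysis, so that no 1,2-dicarbonyl chromophore is irradiated. From 17, Et3N in CH2Cl2 would add the secondary amide nitrogen to the ketone to give the hydroxy lactam 1-allyloxy-3-hydroxy-3-methyl-4-(2-nitrobenzyl)-6-[(1-Boc-7-prenylindol-3-yl)methyl]piperazine-2,5-dione F2. MsCl and Et3N would dehydrate it to the enamide 1-allyloxy-3-methylidene-4-(2-nitrobenzyl)-6-[(1-Boc-7-prenylindol-3-yl)methyl]piperazine-2,5-dione F3. Irradiation of F3 at 365 nm with the same diene trap then removes the nitrobenzyl group, and the N4–H enamide tautomerizes to the aromatic ring, rejoining the route at 20.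

**Step 5.** Protonation of the indole-conjugated enol ether may be slow under the mild acidity used. Forcing it risks loss of the Boc group or self-condensation of the aldehyde. The fallback reaches 10 by oxidation instead of hydrolysis. From 7, Wittig methylenation with Ph3P=CH2 would give tert-butyl 3-ethenyl-7-prenylindole-1-carboxylate F4. 9-BBN hydroborates its monosubstituted olefin at the terminal carbon and leaves the trisubstituted prenyl olefin alone, and NaBO3·4H2O oxidation gives tert-butyl 3-(2-hydroxyethyl)-7-prenylindole-1-carboxylate F5. Buffered Dess–Martin oxidation gives 10, which is condensed in the same flask with 9 and pyridine to return at 11.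

**Step 1.** The indolyl potassium may be alkylated at nitrogen or C3 if the exchange is incomplete or the mixture warms. Attack at the tertiary allylic terminus would give the 1,1-dimethylallyl isomer. The fallback replaces the organolithium alkylation by a cross-coupling. From 2, zinc dust and LiCl in THF would give prenylzinc bromide F6. F6 is coupled with 1 using Pd(OAc)2 and the biarylphosphine CPhos (Negishi coupling with ligand-controlled selectivity for the linear allyl isomer) to come back at 4. An excess of F6 allows for any consumption by the N–H.

**Step 10.** Methylation at C6 or N4 of the ambident anion, or air oxidation of the electron-rich hydroxypyrazinone 20, may lower the return. The fallback changes the mechanism. From 20, (trimethylsilyl)diazomethane in toluene–methanol methylates by proton transfer from the C5 hydroxyl to the diazo carbon. The ion pair then collapses at the oxygen that carried the proton, arriving at 21 without new intermediates.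

## Further compounds

F1 | step 8 | tert-butyl 3-{2-[(allyloxy)((2S)-2-hydroxypropanoyl)amino]-3-[(2-nitrobenzyl)amino]-3-oxopropyl}-7-prenylindole-1-carboxylate (both C6 epimers) | C[C@H](O)C(=O)N(OCC=C)C(Cc1cn(C(=O)OC(C)(C)C)c2c(CC=C(C)C)cccc12)C(=O)NCc1ccccc1[N+](=O)[O-]
F2 | step 9 | 1-allyloxy-3-hydroxy-3-methyl-4-(2-nitrobenzyl)-6-[(1-Boc-7-prenylindol-3-yl)methyl]piperazine-2,5-dione (racemic diastereomer mixture) | CC1(O)N(Cc2ccccc2[N+](=O)[O-])C(=O)C(Cc2cn(C(=O)OC(C)(C)C)c3c(CC=C(C)C)cccc23)N(OCC=C)C1=O
F3 | step 9 | racemic 1-allyloxy-3-methylidene-4-(2-nitrobenzyl)-6-[(1-Boc-7-prenylindol-3-yl)methyl]piperazine-2,5-dione | C=C1N(Cc2ccccc2[N+](=O)[O-])C(=O)C(Cc2cn(C(=O)OC(C)(C)C)c3c(CC=C(C)C)cccc23)N(OCC=C)C1=O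
F4 | step 5 | tert-butyl 3-ethenyl-7-prenylindole-1-carboxylate | C=Cc1cn(C(=O)OC(C)(C)C)c2c(CC=C(C)C)cccc12
F5 | step 5 | tert-butyl 3-(2-hydroxyethyl)-7-prenylindole-1-carboxylate | OCCc1cn(C(=O)OC(C)(C)C)c2c(CC=C(C)C)cccc12
F6 | step 1 | prenylzinc bromide | CC(C)=CC[Zn]Br
F0 | step 10 | none | none
A1 | alternative 1 | [3-(3-methylbut-2-en-1-yl)-2-oxocyclohexyl]acetaldehyde (diastereomer mixture) | CC(C)=CCC1CCCC(CC=O)C1=O
A2 | alternative 1 | racemic 7-prenyl-4,5,6,7-tetrahydro-1H-indole | CC(C)=CCC1CCCc2cc[nH]c21
A3 | alternative 2 | N-(but-3-yn-1-yl)-4-methyl-N-(5-methylhex-4-en-1-yn-1-yl)benzenesulfonamide | C#CCCN(C#CCC=C(C)C)S(=O)(=O)c1ccc(C)cc1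
A4 | alternative 2 | acetylene | C#C
A5 | alternative 2 | 7-prenyl-1-tosylindoline | CC(C)=CCc1cccc2c1N(S(=O)(=O)c1ccc(C)cc1)CC2
A6 | alternative 3 | (2S)-N-(benzyloxy)-2-{[2-oxo-3-(7-prenyl-1H-indol-3-yl)propanoyl]amino}propanamide | C[C@H](NC(=O)C(=O)Cc1c[nH]c2c(CC=C(C)C)cccc12)C(=O)NOCc1ccccc1
A7 | alternative 3 | (3S,6Z)-1-(benzyloxy)-3-methyl-6-[(7-prenyl-1H-indol-3-yl)methylidene]piperazine-2,5-dione | C[C@@H]1NC(=O)/C(=C/c2c[nH]c3c(CC=C(C)C)cccc23)N(OCc2ccccc2)C1=O
A8 | alternative 3 | 2-oxo-3-(7-prenyl-1H-indol-3-yl)propanoic acid | CC(C)=CCc1cccc2c(CC(=O)C(=O)O)c[nH]c12
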